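**Plan**

1. Retrosynthesis: the interflavan bond C4(upper, catechol unit)–C6(lower, 4‑hydroxyphenyl unit) is cut first (Friedel–Crafts union of a C4‑activated 2,3‑cis‑flavan‑3‑ol with a diol‑protected all‑cis flavan‑3,4‑diol). In each half the pyran ring is then cut at C3–C4 and O1–C2, back to one salicylaldehyde (3) and a cinnamaldehyde (5 or 14).
2. Enabling feature: in both units O‑1 and C‑4 sit ortho on the 7,8‑dioxygenated A‑ring (a masked salicylaldehyde), and C‑2 is the benzylic carbon next to the B‑ring (the β‑carbon of a cinnamaldehyde). Once O1–C2 is made, the α‑carbon (C‑3) is held six atoms from the formyl carbon (C‑4), and an aldol condensation closes ring C at C3–C4. The formyl group left on C‑3 is a helper, later turned into the C‑3 oxygen by Baeyer–Villiger oxidation.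
3. Forward order: ring C of the upper unit (step 4, elaborated in 5–7), ring C of the lower unit (step 9, elaborated in 10–15), union at C4–C6 (step 16), carbonate removal and global debenzylation (17–18).
4. Stereochemistry: C‑2 of both units comes from the prolinol catalyst in the domino step. C‑3 comes from L‑Selectride reduction of the flavan‑3‑ones (2,3‑cis). Lower C‑4 comes from NaBH4 reduction anti to the axial 3‑OH (all‑cis). Upper C‑4 comes from arene attack trans to the 3‑OH (3,4‑trans).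

Key step: step 4

Remark: flavan numbering is used; "upper unit" is the 4‑aryl‑flavan‑3‑ol with the catechol B‑ring, "lower unit" the flavan‑3,4‑diol; Bn = benzyl.
Assumption: the (S)‑diarylprolinol silyl ether directs the phenol oxygen to the enal β‑face that gives the (2R)‑chromenes (face‑shielding model of its E‑iminium ions); the antipodal catalyst is equally available should the sense be opposite.

**Route**

Step 1
Reactants: 1 2,3,4-trihydroxybenzaldehyde
Product: 2 2,3,4-tris(benzyloxy)benzaldehyde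
Conditions: BnBr (3.5 equiv), K2CO3, DMF, 60 °C
Reagents that add atoms: benzyl bromide, BrCc1ccccc1
Why: Williamson ether synthesis on all three phenols (the chelated 2‑OH included under forcing conditions) installs benzyl ethers that fall only in the final hydrogenolysis.

Step 2
Reactants: 2 2,3,4-tris(benzyloxy)benzaldehyde
Product: 3 3,4-bis(benzyloxy)-2-hydroxybenzaldehyde
Conditions: MgBr2·OEt2 (1.2 equiv), toluene/Et2O, 80 °C; 1 M HCl work-up
Reagents that add atoms: none
Why: Chelation-controlled Lewis-acid ether cleavage, in which Mg(II) held between the formyl oxygen and the ortho ether oxygen activates only the 2‑O‑benzyl group for attack by bromide, frees the phenol that becomes O‑1.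

Step 3
Reactants: 4 3,4-bis(benzyloxy)benzaldehyde
Product: 5 (E)-3-[3,4-bis(benzyloxy)phenyl]prop-2-enal
Conditions: Ph3P=CHCHO (1.1 equiv), toluene, 80 °C
Reagents that add atoms: (triphenylphosphoranylidene)acetaldehyde, O=CC=P(c1ccccc1)(c1ccccc1)c1ccccc1
Why: Wittig olefination with a stabilised ylide should give the E‑enal, whose α‑ and β‑carbons become C‑3 and C‑2 of the upper unit.

Step 4
Reactants: 3 3,4-bis(benzyloxy)-2-hydroxybenzaldehyde; 5 (E)-3-[3,4-bis(benzyloxy)phenyl]prop-2-enal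
Product: 8 (R)-2-[3,4-bis(benzyloxy)phenyl]-7,8-bis(benzyloxy)-2H-chromene-3-carbaldehyde, via oxa-Michael adduct 6 (not isolated), via aldol adduct 7 (not isolated)
Conditions: 3 (1.2 equiv), (S)-α,α-diphenylprolinol trimethylsilyl ether (20 mol %), 2-nitrobenzoic acid (20 mol %), 4 Å MS, toluene, rt
Reagents that add atoms: none
Why: The amine condenses with 5 to an E‑iminium ion shielded on one face by the CPh2(OTMS) group; the phenol oxygen of 3 adds to the β‑carbon from the open face (oxa‑Michael, O1–C2, C‑2 = R), the enamine carbon so formed (C‑3) attacks the ortho‑formyl carbon (C‑4) of the same A‑ring, and loss of water with iminium hydrolysis releases 8. The closest known reaction type is the amine‑catalysed domino oxa‑Michael/aldol condensation of salicylaldehydes with enals to 2‑substituted 2H‑chromene‑3‑carbaldehydes. Ring C closes by a 6‑(enolexo)‑exo‑trig aldol addition of C‑3 to the C‑4 carbonyl, made irreversible by dehydration to the conjugated enal. The single new stereocentre, C‑2, is under catalyst control (face shielding of the iminium ion), while C‑3 and C‑4 leave the step as sp2 carbons and are set in steps 6, 7 and 16. The step needs the aldol closure to outrun retro‑oxa‑Michael cleavage, which would erode the ee; the ortho relation of O‑1 and the formyl group on the A‑ring secures this because the closure is intramolecular and six‑membered. It also needs O‑ rather than C‑attack of the phenol, which the hydrogen‑bonded, acid‑buffered phenol and the hard iminium β‑carbon favour.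

Step 5
Reactants: 8 (R)-2-[3,4-bis(benzyloxy)phenyl]-7,8-bis(benzyloxy)-2H-chromene-3-carbaldehyde
Product: 10 (R)-2-[3,4-bis(benzyloxy)phenyl]-7,8-bis(benzyloxy)chroman-3-one, via enol formate 9 (not isolated)
Conditions: mCPBA (1.1 equiv), CH2Cl2, 0 °C; aq. Na2S2O3/NaHCO3 wash; then KHCO3 (cat.), MeOH/THF, 0 °C
Reagents that add atoms: 3-chloroperoxybenzoic acid, OOC(=O)c1cccc(Cl)c1
Why: Baeyer–Villiger oxidation in which the electron‑rich, α‑substituted alkenyl carbon C‑3 should migrate in preference to hydride (as in the peracid conversion of α‑alkylcinnamaldehydes into arylacetones), followed by mild methanolysis of enol formate 9, which releases the ketone by protonation at C‑4 without touching C‑2.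

Step 6
Reactants: 10 (R)-2-[3,4-bis(benzyloxy)phenyl]-7,8-bis(benzyloxy)chroman-3-one
Product: 11 (2R,3R)-2-[3,4-bis(benzyloxy)phenyl]-7,8-bis(benzyloxy)chroman-3-ol
Conditions: L-Selectride (1.5 equiv), LiBr, THF, −78 °C; H2O quench
Reagents that add atoms: none
Why: Diastereoselective ketone reduction in which the bulky trialkylborohydride attacks the C‑3 carbonyl from the face opposite the adjacent 2‑aryl group (equatorial attack), so the new 3‑OH is axial and cis to the aryl group (3R), the known behaviour of flavan‑3‑ones.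

Step 7
Reactants: 11 (2R,3R)-2-[3,4-bis(benzyloxy)phenyl]-7,8-bis(benzyloxy)chroman-3-ol
Product: 12 (2R,3R,4S)-2-[3,4-bis(benzyloxy)phenyl]-7,8-bis(benzyloxy)-4-(2-ethoxyethoxy)chroman-3-ol
Conditions: DDQ (2 equiv), 2-ethoxyethanol (10 equiv), CH2Cl2, rt
Reagents that add atoms: 2-ethoxyethanol, CCOCCO
Why: DDQ-mediated benzylic oxidation (hydride abstraction at C‑4, para to the 7‑benzyloxy group and ortho to O‑1) followed by capture of the alcohol trans to the axial 3‑OH should give the 4β‑ether (4S), a leaving group of the type used for flavan C‑4 electrophiles.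

Step 8
Reactants: 13 4-(benzyloxy)benzaldehyde
Product: 14 (E)-3-[4-(benzyloxy)phenyl]prop-2-enal
Conditions: Ph3P=CHCHO (1.1 equiv), toluene, 80 °C
Reagents that add atoms: (triphenylphosphoranylidene)acetaldehyde, O=CC=P(c1ccccc1)(c1ccccc1)c1ccccc1
Why: Wittig olefination with the stabilised ylide should give the E‑enal that supplies C‑2, C‑3 and the B‑ring of the lower unit.

Step 9
Reactants: 3 3,4-bis(benzyloxy)-2-hydroxybenzaldehyde; 14 (E)-3-[4-(benzyloxy)phenyl]prop-2-enal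
Product: 17 (R)-7,8-bis(benzyloxy)-2-[4-(benzyloxy)phenyl]-2H-chromene-3-carbaldehyde, via oxa-Michael adduct 15 (not isolated), via aldol adduct 16 (not isolated)
Conditions: 3 (1.2 equiv), (S)-α,α-diphenylprolinol trimethylsilyl ether (20 mol %), 2-nitrobenzoic acid (20 mol %), 4 Å MS, toluene, rt
Reagents that add atoms: none
Why: The same amine‑catalysed domino oxa‑Michael/aldol condensation as in step 4 builds ring C of the lower unit, with C‑2 (R) set by the catalyst in the oxa‑Michael event.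

Step 10
Reactants: 17 (R)-7,8-bis(benzyloxy)-2-[4-(benzyloxy)phenyl]-2H-chromene-3-carbaldehyde
Product: 19 (R)-7,8-bis(benzyloxy)-2-[4-(benzyloxy)phenyl]chroman-3-one, via enol formate 18 (not isolated)
Conditions: mCPBA (1.1 equiv), CH2Cl2, 0 °C; aq. Na2S2O3/NaHCO3 wash; then KHCO3 (cat.), MeOH/THF, 0 °C
Reagents that add atoms: 3-chloroperoxybenzoic acid, OOC(=O)c1cccc(Cl)c1
Why: Baeyer–Villiger oxidation with alkenyl migration and methanolysis of enol formate 18, as in step 5, converts the helper formyl group into the C‑3 carbonyl.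

Step 11
Reactants: 19 (R)-7,8-bis(benzyloxy)-2-[4-(benzyloxy)phenyl]chroman-3-one
Product: 20 (2R,3R)-7,8-bis(benzyloxy)-2-[4-(benzyloxy)phenyl]chroman-3-ol
Conditions: L-Selectride (1.5 equiv), LiBr, THF, −78 °C; H2O quench
Reagents that add atoms: none
Why: Diastereoselective ketone reduction from the face opposite the 2‑aryl group, as in step 6, should give the axial 3‑OH cis to the aryl group (3R).

Step 12
Reactants: 20 (2R,3R)-7,8-bis(benzyloxy)-2-[4-(benzyloxy)phenyl]chroman-3-ol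
Product: 21 (2R,3R,4S)-7,8-bis(benzyloxy)-2-[4-(benzyloxy)phenyl]chromane-3,4-diol
Conditions: DDQ (2 equiv), CH2Cl2/H2O (20:1), rt
Reagents that add atoms: water, O
Why: DDQ-mediated benzylic oxidation at C‑4 with capture of water trans to the axial 3‑OH should give the 3,4‑trans diol, which puts oxygen on C‑4 (its configuration is corrected in steps 13–14).

Step 13
Reactants: 21 (2R,3R,4S)-7,8-bis(benzyloxy)-2-[4-(benzyloxy)phenyl]chromane-3,4-diol
Product: 22 (2R,3S)-7,8-bis(benzyloxy)-2-[4-(benzyloxy)phenyl]-3-hydroxychroman-4-one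
Conditions: activated MnO2 (15 equiv), CH2Cl2, rt
Reagents that add atoms: none
Why: Chemoselective oxidation of the benzylic 4‑OH by activated MnO2 under neutral conditions should leave the non‑benzylic 3‑OH and the C‑2/C‑3 centres untouched (the trans‑diaxial diol cannot form a cyclic manganate, so glycol cleavage is disfavoured).

Step 14
Reactants: 22 (2R,3S)-7,8-bis(benzyloxy)-2-[4-(benzyloxy)phenyl]-3-hydroxychroman-4-one
Product: 23 (2R,3R,4R)-7,8-bis(benzyloxy)-2-[4-(benzyloxy)phenyl]chromane-3,4-diol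
Conditions: NaBH4, MeOH/THF, −40 °C
Reagents that add atoms: none
Why: Substrate-controlled carbonyl reduction in which hydride adds to C‑4 anti to the axial 3‑OH (axial attack on the half‑chair with the 2‑aryl group equatorial) should place the new 4‑OH cis to the 3‑OH (4R), giving the all‑cis diol as known for 2,3‑cis‑dihydroflavonols.

Step 15
Reactants: 23 (2R,3R,4R)-7,8-bis(benzyloxy)-2-[4-(benzyloxy)phenyl]chromane-3,4-diol
Product: 24 cis-fused 3,4-cyclic carbonate of diol 23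
Conditions: CDI (1.5 equiv), DMAP (cat.), THF, rt
Reagents that add atoms: 1,1'-carbonyldiimidazole, O=C(n1ccnc1)n1ccnc1
Why: Cyclic carbonate formation by acyl transfer from CDI ties the benzylic 4‑oxygen into a cis‑fused ring, so that any C4–O heterolysis in the next step can only reclose and the lower unit acts purely as a nucleophile.

Step 16
Reactants: 12 (2R,3R,4S)-2-[3,4-bis(benzyloxy)phenyl]-7,8-bis(benzyloxy)-4-(2-ethoxyethoxy)chroman-3-ol; 24 cis-fused 3,4-cyclic carbonate of diol 23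
Product: 25 C4(upper)–C6(lower) linked dimer as hepta-O-benzyl ether and lower-unit 3,4-cyclic carbonate
Conditions: 24 (3 equiv, excess recovered), TMSOTf (0.3 equiv), CH2Cl2, −78 → −30 °C; Et3N quench
Reagents that add atoms: none
Why: Lewis-acid-promoted Friedel–Crafts alkylation of the proanthocyanidin type, in which TMSOTf ionises the 4‑(2‑ethoxyethoxy) group of 12 and C‑6 of 24 (ortho to the 7‑oxygen, para to O‑1) attacks C‑4 trans to the axial 3‑OH, should set the upper C‑4 centre 3,4‑trans, while the excess of 24 suppresses self‑condensation of 12.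

Step 17
Reactants: 25 C4(upper)–C6(lower) linked dimer as hepta-O-benzyl ether and lower-unit 3,4-cyclic carbonate
Product: 26 hepta-O-benzyl ether of the target with all three alcohols free
Conditions: K2CO3 (0.2 equiv), MeOH/THF, rt
Reagents that add atoms: none
Why: Base-catalysed transesterification (carbonate methanolysis) frees the lower 3,4‑diol without affecting the benzyl ethers or any stereocentre.

Step 18
Reactants: 26 hepta-O-benzyl ether of the target with all three alcohols free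
Product: 27 (2R,3R,4R)-6-[(2R,3R,4S)-2-(3,4-dihydroxyphenyl)-3,7,8-trihydroxychroman-4-yl]-2-(4-hydroxyphenyl)chromane-3,4,7,8-tetrol
Conditions: H2 (1 atm), 20% Pd(OH)2/C, THF/MeOH/H2O, rt
Reagents that add atoms: none
Why: Catalytic hydrogenolysis of the seven aryl benzyl ethers under neutral conditions, under which the secondary benzylic 4‑OH and the diarylmethine C‑4 are expected to persist, should release the target.

**Compound list**

1 | 2,3,4-trihydroxybenzaldehyde | O=Cc1ccc(O)c(O)c1O | starting material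
2 | 2,3,4-tris(benzyloxy)benzaldehyde | O=Cc1ccc(OCc2ccccc2)c(OCc2ccccc2)c1OCc1ccccc1 | intermediate
3 | 3,4-bis(benzyloxy)-2-hydroxybenzaldehyde | O=Cc1ccc(OCc2ccccc2)c(OCc2ccccc2)c1O | intermediate
4 | 3,4-bis(benzyloxy)benzaldehyde | O=Cc1ccc(OCc2ccccc2)c(OCc2ccccc2)c1 | starting material
5 | (E)-3-[3,4-bis(benzyloxy)phenyl]prop-2-enal | O=C/C=C/c1ccc(OCc2ccccc2)c(OCc2ccccc2)c1 | intermediate
6 | oxa-Michael adduct: (S)-3-[3,4-bis(benzyloxy)phenyl]-3-[2,3-bis(benzyloxy)-6-formylphenoxy]propanal (free-aldehyde form of the catalyst-bound enamine) | O=CC[C@H](Oc1c(C=O)ccc(OCc2ccccc2)c1OCc1ccccc1)c1ccc(OCc2ccccc2)c(OCc2ccccc2)c1 | intermediate (not isolated)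
7 | aldol adduct: (2S)-2-[3,4-bis(benzyloxy)phenyl]-7,8-bis(benzyloxy)-4-hydroxychromane-3-carbaldehyde, C-3/C-4 undefined (free-aldehyde form) | O=CC1C(O)c2ccc(OCc3ccccc3)c(OCc3ccccc3)c2O[C@@H]1c1ccc(OCc2ccccc2)c(OCc2ccccc2)c1 | intermediate (not isolated)
8 | (R)-2-[3,4-bis(benzyloxy)phenyl]-7,8-bis(benzyloxy)-2H-chromene-3-carbaldehyde | O=CC1=Cc2ccc(OCc3ccccc3)c(OCc3ccccc3)c2O[C@@H]1c1ccc(OCc2ccccc2)c(OCc2ccccc2)c1 | intermediate
9 | enol formate: (R)-2-[3,4-bis(benzyloxy)phenyl]-7,8-bis(benzyloxy)-2H-chromen-3-yl formate | O=COC1=Cc2ccc(OCc3ccccc3)c(OCc3ccccc3)c2O[C@@H]1c1ccc(OCc2ccccc2)c(OCc2ccccc2)c1 | intermediate (not isolated)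
10 | (R)-2-[3,4-bis(benzyloxy)phenyl]-7,8-bis(benzyloxy)chroman-3-one | O=C1Cc2ccc(OCc3ccccc3)c(OCc3ccccc3)c2O[C@@H]1c1ccc(OCc2ccccc2)c(OCc2ccccc2)c1 | intermediate
11 | (2R,3R)-2-[3,4-bis(benzyloxy)phenyl]-7,8-bis(benzyloxy)chroman-3-ol (2,3-cis) | O[C@@H]1Cc2ccc(OCc3ccccc3)c(OCc3ccccc3)c2O[C@@H]1c1ccc(OCc2ccccc2)c(OCc2ccccc2)c1 | intermediate
12 | (2R,3R,4S)-2-[3,4-bis(benzyloxy)phenyl]-7,8-bis(benzyloxy)-4-(2-ethoxyethoxy)chroman-3-ol (2,3-cis-3,4-trans) | O[C@@H]1[C@@H](OCCOCC)c2ccc(OCc3ccccc3)c(OCc3ccccc3)c2O[C@@H]1c1ccc(OCc2ccccc2)c(OCc2ccccc2)c1 | intermediate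
13 | 4-(benzyloxy)benzaldehyde | O=Cc1ccc(OCc2ccccc2)cc1 | starting material
14 | (E)-3-[4-(benzyloxy)phenyl]prop-2-enal | O=C/C=C/c1ccc(OCc2ccccc2)cc1 | intermediate
15 | oxa-Michael adduct: (S)-3-[4-(benzyloxy)phenyl]-3-[2,3-bis(benzyloxy)-6-formylphenoxy]propanal (free-aldehyde form of the catalyst-bound enamine) | O=CC[C@H](Oc1c(C=O)ccc(OCc2ccccc2)c1OCc1ccccc1)c1ccc(OCc2ccccc2)cc1 | intermediate (not isolated)
16 | aldol adduct: (2S)-7,8-bis(benzyloxy)-2-[4-(benzyloxy)phenyl]-4-hydroxychromane-3-carbaldehyde, C-3/C-4 undefined (free-aldehyde form) | O=CC1C(O)c2ccc(OCc3ccccc3)c(OCc3ccccc3)c2O[C@@H]1c1ccc(OCc2ccccc2)cc1 | intermediate (not isolated)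
17 | (R)-7,8-bis(benzyloxy)-2-[4-(benzyloxy)phenyl]-2H-chromene-3-carbaldehyde | O=CC1=Cc2ccc(OCc3ccccc3)c(OCc3ccccc3)c2O[C@@H]1c1ccc(OCc2ccccc2)cc1 | intermediate
18 | enol formate: (R)-7,8-bis(benzyloxy)-2-[4-(benzyloxy)phenyl]-2H-chromen-3-yl formate | O=COC1=Cc2ccc(OCc3ccccc3)c(OCc3ccccc3)c2O[C@@H]1c1ccc(OCc2ccccc2)cc1 | intermediate (not isolated)
19 | (R)-7,8-bis(benzyloxy)-2-[4-(benzyloxy)phenyl]chroman-3-one | O=C1Cc2ccc(OCc3ccccc3)c(OCc3ccccc3)c2O[C@@H]1c1ccc(OCc2ccccc2)cc1 | intermediate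
20 | (2R,3R)-7,8-bis(benzyloxy)-2-[4-(benzyloxy)phenyl]chroman-3-ol (2,3-cis) | O[C@@H]1Cc2ccc(OCc3ccccc3)c(OCc3ccccc3)c2O[C@@H]1c1ccc(OCc2ccccc2)cc1 | intermediate
21 | (2R,3R,4S)-7,8-bis(benzyloxy)-2-[4-(benzyloxy)phenyl]chromane-3,4-diol (2,3-cis-3,4-trans) | O[C@@H]1[C@@H](O)c2ccc(OCc3ccccc3)c(OCc3ccccc3)c2O[C@@H]1c1ccc(OCc2ccccc2)cc1 | intermediate
22 | (2R,3S)-7,8-bis(benzyloxy)-2-[4-(benzyloxy)phenyl]-3-hydroxychroman-4-one (2,3-cis) | O[C@@H]1C(=O)c2ccc(OCc3ccccc3)c(OCc3ccccc3)c2O[C@@H]1c1ccc(OCc2ccccc2)cc1 | intermediate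
23 | (2R,3R,4R)-7,8-bis(benzyloxy)-2-[4-(benzyloxy)phenyl]chromane-3,4-diol (all-cis) | O[C@@H]1[C@H](O)c2ccc(OCc3ccccc3)c(OCc3ccccc3)c2O[C@@H]1c1ccc(OCc2ccccc2)cc1 | intermediate
24 | cis-fused 3,4-cyclic carbonate of diol 23 (configuration of 23 retained) | O=C1O[C@@H]2[C@H](O1)c1ccc(OCc3ccccc3)c(OCc3ccccc3)c1O[C@@H]2c1ccc(OCc2ccccc2)cc1 | intermediate
25 | dimer carbonate: carbonate 24 bearing at C-6 the (2R,3R)-2-[3,4-bis(benzyloxy)phenyl]-7,8-bis(benzyloxy)-3-hydroxychroman-4-yl group, C-4 aryl bond trans to its 3-OH | C(c1ccccc1)Oc1ccc([C@H]2Oc3c(cc([C@H]4c5ccc(OCc6ccccc6)c(OCc6ccccc6)c5O[C@H](c5ccc(OCc6ccccc6)c(OCc6ccccc6)c5)[C@@H]4O)c(OCc4ccccc4)c3OCc3ccccc3)[C@@H](OC(=O)O7)[C@H]27)cc1 | intermediate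
26 | hepta-O-benzyl ether of 27 (all seven phenolic oxygens benzylated, three alcohols free, stereocentres as in 27) | C(c1ccccc1)Oc1ccc([C@H]2Oc3c(cc([C@H]4c5ccc(OCc6ccccc6)c(OCc6ccccc6)c5O[C@H](c5ccc(OCc6ccccc6)c(OCc6ccccc6)c5)[C@@H]4O)c(OCc4ccccc4)c3OCc3ccccc3)[C@@H](O)[C@H]2O)cc1 | intermediate
27 | (2R,3R,4R)-6-[(2R,3R,4S)-2-(3,4-dihydroxyphenyl)-3,7,8-trihydroxychroman-4-yl]-2-(4-hydroxyphenyl)chromane-3,4,7,8-tetrol | Oc1ccc([C@H]2Oc3c(cc([C@H]4c5ccc(O)c(O)c5O[C@H](c5ccc(O)c(O)c5)[C@@H]4O)c(O)c3O)[C@@H](O)[C@H]2O)cc1 | target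

**Totals**

Total step count: 18. Longest linear sequence: 12 steps (1 → 2 → 3 → 17 → 19 → 20 → 21 → 22 → 23 → 24 → 25 → 26 → 27).

**Steps most likely to fail**

Step 16 (union). The 7,8‑dibenzyloxylated A‑ring of 24 is a weak π‑nucleophile. The C‑4 cation from 12 may therefore be intercepted by C‑6 of a second molecule of 12 (self‑condensation to oligomers) or collapse by proton loss from C‑3 before 24 reacts. The fallback replaces the excess of nucleophile by a blocking group and sets out from 11. Bromination with NBS (CH2Cl2, −78 → 0 °C) at the activated C‑6 should give (2R,3R)-6-bromo-2-[3,4-bis(benzyloxy)phenyl]-7,8-bis(benzyloxy)chroman-3-ol F1. DDQ/2‑ethoxyethanol as in step 7 then gives (2R,3R,4S)-6-bromo-2-[3,4-bis(benzyloxy)phenyl]-7,8-bis(benzyloxy)-4-(2-ethoxyethoxy)chroman-3-ol F2, which can no longer serve as a nucleophile at C‑6. TMSOTf‑promoted coupling with about 1.5 equiv of 24 at −40 → 0 °C gives the 6‑bromo (upper unit) analogue of 25 F3, and K2CO3/MeOH gives the 6‑bromo (upper unit) analogue of 26 F4. Hydrogenolysis over Pd(OH)2/C in the presence of Et3N removes the aryl bromide together with the benzyl ethers, and the route is rejoined at 27.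

Step 5 (formyl to carbonyl). In the Criegee adduct hydride may migrate instead of the alkenyl carbon (giving the carboxylic acid), the enol formate may be oxidised further by residual peracid, or C‑2 may epimerise during deformylation. The fallback degrades the helper group by a nitrogen‑based rearrangement and sets out from 8. Pinnick oxidation (NaClO2, NaH2PO4, 2‑methyl‑2‑butene, t‑BuOH/H2O) gives (R)-2-[3,4-bis(benzyloxy)phenyl]-7,8-bis(benzyloxy)-2H-chromene-3-carboxylic acid F5. Curtius rearrangement (DPPA, Et3N, t‑BuOH/toluene, 80 °C) gives tert-butyl N-{(R)-2-[3,4-bis(benzyloxy)phenyl]-7,8-bis(benzyloxy)-2H-chromen-3-yl}carbamate F6. Acidic hydrolysis of this enecarbamate (aq. HCl, THF, rt) returns to the route at 10.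

Step 4 (key step). Iminium formation from the electron‑rich enal may be slow, and reversible oxa‑Michael addition may erode the enantiomeric purity at C‑2 before or after the aldol closure. The fallback sets C‑2 by metal catalysis and closes C3–C4 by metathesis; it sets out from 3 and 5 and returns at 10.
- Wittig methylenation of 3 (Ph3P=CH2, THF) gives 2,3-bis(benzyloxy)-6-vinylphenol F7.
- Reduction of 5 (NaBH4, MeOH, 0 °C) gives (E)-3-[3,4-bis(benzyloxy)phenyl]prop-2-en-1-ol F8, and ClCO2Me/pyridine gives (E)-3-[3,4-bis(benzyloxy)phenyl]allyl methyl carbonate F9.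
- Iridium‑catalysed enantioselective allylic etherification of F9 with F7 ([Ir(cod)Cl]2, chiral phosphoramidite, THF; ligand enantiomer chosen for the S‑ether) gives the branched ether (S)-1,2-bis(benzyloxy)-3-({1-[3,4-bis(benzyloxy)phenyl]prop-2-en-1-yl}oxy)-4-vinylbenzene F10.
- Ring‑closing metathesis (second‑generation Ru benzylidene catalyst, CH2Cl2, 40 °C) forms the C3=C4 bond and gives (S)-2-[3,4-bis(benzyloxy)phenyl]-7,8-bis(benzyloxy)-2H-chromene F11.
- Hydroboration–oxidation (BH3·THF; NaOH/H2O2), anti to the 2‑aryl group, gives (2R,3S)-2-[3,4-bis(benzyloxy)phenyl]-7,8-bis(benzyloxy)chroman-3-ol F12.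
- Oxidation with DMP (CH2Cl2, rt) gives 10.

**Further compounds**

F1 | step 16 | (2R,3R)-6-bromo-2-[3,4-bis(benzyloxy)phenyl]-7,8-bis(benzyloxy)chroman-3-ol | O[C@@H]1Cc2cc(Br)c(OCc3ccccc3)c(OCc3ccccc3)c2O[C@@H]1c1ccc(OCc2ccccc2)c(OCc2ccccc2)c1
F2 | step 16 | (2R,3R,4S)-6-bromo-2-[3,4-bis(benzyloxy)phenyl]-7,8-bis(benzyloxy)-4-(2-ethoxyethoxy)chroman-3-ol | O[C@@H]1[C@@H](OCCOCC)c2cc(Br)c(OCc3ccccc3)c(OCc3ccccc3)c2O[C@@H]1c1ccc(OCc2ccccc2)c(OCc2ccccc2)c1
F3 | step 16 | 6-bromo (upper unit) analogue of 25 | C(c1ccccc1)Oc1ccc([C@H]2Oc3c(cc([C@H]4c5cc(Br)c(OCc6ccccc6)c(OCc6ccccc6)c5O[C@H](c5ccc(OCc6ccccc6)c(OCc6ccccc6)c5)[C@@H]4O)c(OCc4ccccc4)c3OCc3ccccc3)[C@@H](OC(=O)O7)[C@H]27)cc1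
F4 | step 16 | 6-bromo (upper unit) analogue of 26 | C(c1ccccc1)Oc1ccc([C@H]2Oc3c(cc([C@H]4c5cc(Br)c(OCc6ccccc6)c(OCc6ccccc6)c5O[C@H](c5ccc(OCc6ccccc6)c(OCc6ccccc6)c5)[C@@H]4O)c(OCc4ccccc4)c3OCc3ccccc3)[C@@H](O)[C@H]2O)cc1
F5 | step 5 | (R)-2-[3,4-bis(benzyloxy)phenyl]-7,8-bis(benzyloxy)-2H-chromene-3-carboxylic acid | OC(=O)C1=Cc2ccc(OCc3ccccc3)c(OCc3ccccc3)c2O[C@@H]1c1ccc(OCc2ccccc2)c(OCc2ccccc2)c1
F6 | step 5 | tert-butyl N-{(R)-2-[3,4-bis(benzyloxy)phenyl]-7,8-bis(benzyloxy)-2H-chromen-3-yl}carbamate | CC(C)(C)OC(=O)NC1=Cc2ccc(OCc3ccccc3)c(OCc3ccccc3)c2O[C@@H]1c1ccc(OCc2ccccc2)c(OCc2ccccc2)c1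
F7 | step 4 | 2,3-bis(benzyloxy)-6-vinylphenol | C=Cc1ccc(OCc2ccccc2)c(OCc2ccccc2)c1O
F8 | step 4 | (E)-3-[3,4-bis(benzyloxy)phenyl]prop-2-en-1-ol | OC/C=C/c1ccc(OCc2ccccc2)c(OCc2ccccc2)c1
F9 | step 4 | (E)-3-[3,4-bis(benzyloxy)phenyl]allyl methyl carbonate | COC(=O)OC/C=C/c1ccc(OCc2ccccc2)c(OCc2ccccc2)c1
F10 | step 4 | (S)-1,2-bis(benzyloxy)-3-({1-[3,4-bis(benzyloxy)phenyl]prop-2-en-1-yl}oxy)-4-vinylbenzene | C=C[C@H](Oc1c(C=C)ccc(OCc2ccccc2)c1OCc1ccccc1)c1ccc(OCc2ccccc2)c(OCc2ccccc2)c1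
F11 | step 4 | (S)-2-[3,4-bis(benzyloxy)phenyl]-7,8-bis(benzyloxy)-2H-chromene | C1=Cc2ccc(OCc3ccccc3)c(OCc3ccccc3)c2O[C@@H]1c1ccc(OCc2ccccc2)c(OCc2ccccc2)c1
F12 | step 4 | (2R,3S)-2-[3,4-bis(benzyloxy)phenyl]-7,8-bis(benzyloxy)chroman-3-ol | O[C@H]1Cc2ccc(OCc3ccccc3)c(OCc3ccccc3)c2O[C@@H]1c1ccc(OCc2ccccc2)c(OCc2ccccc2)c1
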